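The γ-lactone is closed at its alkyl C–O bond: the C19 carboxyl on C4 adds to C6, the β-carbon of an exocyclic enone whose carbonyl is C10, the latent tertiary carbinol of ring A. The enone comes from a catalytic asymmetric methyl conjugate addition with aldol trapping. Acid then frees the carboxylic acid, and the reversible 5-endo oxa-Michael closure sets C5 and C6 from C4 under thermodynamic control (cis-fused lactone, side chain on the convex face). C10 is then methylenated and hydrated, and the bicyclo[3.2.1]octenone is grown on the side chain by a catalyst-controlled Diels–Alder reaction and a ketyl–alkyne cyclisation.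

Key step: step 4

Remark: atom labels are those of the 9,10-seco-ent-kaurane skeleton (C19 = lactone carbonyl on C4, C18/C20 = methyls on C4/C10, C6 = lactone O–CH, C7 = linking CH2, C8/C13 = bridgeheads, C9 = ketone, C14 = one-carbon bridge, C15 = acetoxy carbon, C16=C17 = methylidene); ring A is the cyclohexane, ring C the six-membered enone ring, ring D the five-membered ring.

Step 1
Reactants: 1 3-oxocyclohex-1-ene-1-carboxylic acid
Product: 2 tert-butyl 3-oxocyclohex-1-ene-1-carboxylate
Conditions: Cl3CC(=NH)OtBu, BF3·OEt2 (cat.), CH2Cl2/cyclohexane, 23 °C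
Reagents that add atoms: tert-butyl 2,2,2-trichloroacetimidate, CC(C)(C)OC(=N)C(Cl)(Cl)Cl
Why: Acid-catalysed O-tert-butylation of the carboxylic acid by the imidate should give the acid-labile ester needed for step 4 without touching the enone; no stereocentre is formed.

Step 2
Reactants: 2 tert-butyl 3-oxocyclohex-1-ene-1-carboxylate; 3 4-oxobutyl acetate
Product: 6 tert-butyl (1R)-2-[4-acetoxy-1-(methanesulfonyloxy)butyl]-1-methyl-3-oxocyclohexane-1-carboxylate, via zinc enolate 4 (not isolated), via zinc aldolate 5 (not isolated)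
Conditions: Me2Zn, (CuOTf)2·C6H6 (2.5 mol%), [Ag(L*)]2 (2.5 mol%, L* = chiral sulfonate-bearing N-heterocyclic carbene), Et2O, −30 °C; then 3, −30 → 0 °C; then MsCl, Et3N, 0 °C
Reagents that add atoms: dimethylzinc, C[Zn]C; methanesulfonyl chloride, CS(=O)(=O)Cl
Why: Copper-catalysed enantioselective conjugate addition of Me2Zn under control of the chiral carbene ligand should set the (R)-quaternary centre C4, the regiodefined zinc enolate then adds to aldehyde 3 at C5 (tandem conjugate addition–aldol) and the aldolate is sulfonylated in the same flask, the two new CH centres (C5, C6) being transient because steps 3 and 4 reset them.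

Step 3
Reactants: 6 tert-butyl (1R)-2-[4-acetoxy-1-(methanesulfonyloxy)butyl]-1-methyl-3-oxocyclohexane-1-carboxylate
Product: 7 tert-butyl (1R)-2-(4-acetoxybutylidene)-1-methyl-3-oxocyclohexane-1-carboxylate
Conditions: DBU, CH2Cl2, 0 → 23 °C
Reagents that add atoms: none
Why: E1cB elimination of the β-sulfonyloxy ketone should give the C5=C6 exocyclic enone; either alkene geometry is acceptable because step 4 is stereoconvergent.

Step 4
Reactants: 7 tert-butyl (1R)-2-(4-acetoxybutylidene)-1-methyl-3-oxocyclohexane-1-carboxylate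
Product: 9 3-[(3R,3aS,7aR)-7a-methyl-1,4-dioxooctahydroisobenzofuran-3-yl]propyl acetate, via enone acid 8 (not isolated)
Conditions: TFA/CH2Cl2 (1:4), 0 → 23 °C
Reagents that add atoms: none
Why: TFA removes the tert-butyl group as isobutene to give acid 8 and protonates the C10 carbonyl, so that the C5=C6 enone becomes a hydroxyallyl cation whose C6 terminus is captured by the carboxyl oxygen; tautomerisation of the enol then places H on C5. The closest known reaction type is the acid-mediated lactonisation of alkylidenesuccinic (β,γ-unsaturated) acids to γ-lactones, i.e. an intramolecular oxa-Michael addition. The γ-lactone ring (O, C19, C4, C5, C6) closes in a 5-endo-trig mode by forming the O–C6 bond, which is feasible because the acceptor is a protonated, cation-like enone and the nucleophile is oxygen. C6 and C5 are both set under thermodynamic control relayed from the C4 quaternary centre: addition and enolisation are reversible in acid, so the cis-fused lactone with the C6 side chain on the convex face (trans to C10) should accumulate whatever the enone geometry. The step needs site selectivity for C6 and survival of the side-chain ester: C6 is the only electrophilic carbon within reach of the carboxyl group, ring closure relieves the allylic strain between the alkylidene group and the C4 quaternary centre, the acetate oxygen is not nucleophilic, and no base is present that could reopen the β-acyloxy ketone by E1cB elimination.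

Step 5
Reactants: 9 3-[(3R,3aS,7aR)-7a-methyl-1,4-dioxooctahydroisobenzofuran-3-yl]propyl acetate
Product: 10 3-[(3R,3aS,7aR)-7a-methyl-4-methylidene-1-oxooctahydroisobenzofuran-3-yl]propyl acetate
Conditions: Zn, CH2Br2, TiCl4, THF/CH2Cl2, 0 → 23 °C
Reagents that add atoms: dibromomethane, BrCBr
Why: Takai–Lombardo methylenation with the non-basic gem-dimetallic reagent should convert the C10 ketone into the exocyclic alkene without E1cB opening of the β-acyloxy ketone and without attack on the lactone or acetate.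

Step 6
Reactants: 10 3-[(3R,3aS,7aR)-7a-methyl-4-methylidene-1-oxooctahydroisobenzofuran-3-yl]propyl acetate
Product: 11 3-[(3R,3aS,4R,7aR)-4-hydroxy-4,7a-dimethyl-1-oxooctahydroisobenzofuran-3-yl]propyl acetate
Conditions: Co(acac)2 (cat.), PhSiH3, O2 (1 atm), THF, 23 °C
Reagents that add atoms: dioxygen, O=O
Why: Mukaiyama hydration: hydrogen-atom transfer to the CH2 terminus gives the tertiary C10 radical, which should be trapped by O2 on the convex face of the cis-fused bicycle (the C19 carbonyl and the C5–C6 bond shield the concave face), placing OH trans to C6 and the new C20 methyl on the lactone side, the peroxide being reduced in situ by the silane.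

Step 7
Reactants: 11 3-[(3R,3aS,4R,7aR)-4-hydroxy-4,7a-dimethyl-1-oxooctahydroisobenzofuran-3-yl]propyl acetate
Product: 12 3-[(3R,3aS,4R,7aR)-4,7a-dimethyl-1-oxo-4-(triethylsilyloxy)octahydroisobenzofuran-3-yl]propyl acetate
Conditions: Et3SiOTf, 2,6-lutidine, CH2Cl2, −78 → 0 °C
Reagents that add atoms: triethylsilyl trifluoromethanesulfonate, CC[Si](CC)(CC)OS(=O)(=O)C(F)(F)F
Why: Silylation of the tertiary alcohol with the reactive silyl triflate masks the only protic group before the Lewis-acid-catalysed cycloaddition; the lactone has no α-hydrogen and cannot be enolised.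

Step 8
Reactants: 12 3-[(3R,3aS,4R,7aR)-4,7a-dimethyl-1-oxo-4-(triethylsilyloxy)octahydroisobenzofuran-3-yl]propyl acetate
Product: 13 (3R,3aS,4R,7aR)-3-(3-hydroxypropyl)-4,7a-dimethyl-4-(triethylsilyloxy)hexahydroisobenzofuran-1(3H)-one
Conditions: K2CO3, MeOH, 0 °C
Reagents that add atoms: none
Why: Transesterification (methanolysis) of the unhindered primary acetate should be much faster than attack on the γ-lactone, whose acyl carbon is shielded by the C4 quaternary centre and which would in any case reclose.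

Step 9
Reactants: 13 (3R,3aS,4R,7aR)-3-(3-hydroxypropyl)-4,7a-dimethyl-4-(triethylsilyloxy)hexahydroisobenzofuran-1(3H)-one
Product: 14 3-[(3R,3aS,4R,7aR)-4,7a-dimethyl-1-oxo-4-(triethylsilyloxy)octahydroisobenzofuran-3-yl]propanal
Conditions: Dess–Martin periodinane, NaHCO3, CH2Cl2, 23 °C
Reagents that add atoms: none
Why: Dess–Martin oxidation of the primary alcohol gives the C15 aldehyde under buffered conditions that leave the silyl ether and lactone intact.

Step 10
Reactants: 14 3-[(3R,3aS,4R,7aR)-4,7a-dimethyl-1-oxo-4-(triethylsilyloxy)octahydroisobenzofuran-3-yl]propanal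
Product: 15 2-{[(3R,3aS,4R,7aR)-4,7a-dimethyl-1-oxo-4-(triethylsilyloxy)octahydroisobenzofuran-3-yl]methyl}prop-2-enal
Conditions: aq. CH2O (37%), pyrrolidine (cat.), EtCO2H (cat.), iPrOH, 45 °C
Reagents that add atoms: formaldehyde, C=O
Why: Amine-catalysed α-methylenation (Mannich condensation then elimination) at C8, the only enolisable position of the aldehyde, should give the 2-substituted acrolein that carries C14.

Step 11
Reactants: 16 glutaconaldehyde potassium salt
Product: 17 (2E,4E)-5-(tert-butyldimethylsilyloxy)penta-2,4-dienal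
Conditions: tBuMe2SiCl, DMF, 0 → 23 °C
Reagents that add atoms: tert-butyldimethylsilyl chloride, CC(C)(C)[Si](C)(C)Cl
Why: O-silylation of the ambident dienolate by the hard silyl chloride should give the all-trans silyl dienol ether.

Step 12
Reactants: 17 (2E,4E)-5-(tert-butyldimethylsilyloxy)penta-2,4-dienal
Product: 18 tert-butyl[(1E,3E)-hexa-1,3-dien-5-yn-1-yloxy]dimethylsilane
Conditions: Me3SiCHN2, LiN(iPr)2, THF, −78 → 0 °C
Reagents that add atoms: (trimethylsilyl)diazomethane, C[Si](C)(C)C=[N+]=[N-]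
Why: Colvin rearrangement: addition of lithiated trimethylsilyldiazomethane to the aldehyde, Peterson-type elimination, loss of N2 and 1,2-hydride shift of the alkylidene carbene should give the terminal alkyne (C16≡C17) under aprotic conditions that spare the silyl dienol ether.

Step 13
Reactants: 15 2-{[(3R,3aS,4R,7aR)-4,7a-dimethyl-1-oxo-4-(triethylsilyloxy)octahydroisobenzofuran-3-yl]methyl}prop-2-enal; 18 tert-butyl[(1E,3E)-hexa-1,3-dien-5-yn-1-yloxy]dimethylsilane
Product: 19 (1S,2S,5S)-2-(tert-butyldimethylsilyloxy)-5-ethynyl-1-{[(3R,3aS,4R,7aR)-4,7a-dimethyl-1-oxo-4-(triethylsilyloxy)octahydroisobenzofuran-3-yl]methyl}cyclohex-3-ene-1-carbaldehyde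
Conditions: oxazaborolidinium triflimide from (R)-α,α-diphenylprolinol, o-tolylboronic acid and Tf2NH (20 mol%), CH2Cl2, −78 → −40 °C
Reagents that add atoms: none
Why: Catalytic asymmetric Diels–Alder reaction: the cationic boron catalyst binds the formyl group of the 2-substituted acrolein and exposes one face of C8=C14 (the (R)-catalyst is proposed from the accepted model for 2-substituted acroleins), the 1-silyloxy group directs C9 onto C8, and endo approach of the formyl group places CHO, OSi and ethynyl all cis, so that C8 and C13 are set by the catalyst and C9 by the endo rule.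

Step 14
Reactants: 19 (1S,2S,5S)-2-(tert-butyldimethylsilyloxy)-5-ethynyl-1-{[(3R,3aS,4R,7aR)-4,7a-dimethyl-1-oxo-4-(triethylsilyloxy)octahydroisobenzofuran-3-yl]methyl}cyclohex-3-ene-1-carbaldehyde
Product: 20 (3R,3aS,4R,7aR)-3-{[(1R,2S,5S,7S)-2-(tert-butyldimethylsilyloxy)-7-hydroxy-6-methylidenebicyclo[3.2.1]oct-3-en-1-yl]methyl}-4,7a-dimethyl-4-(triethylsilyloxy)hexahydroisobenzofuran-1(3H)-one
Conditions: SmI2, HMPA, t-BuOH, THF, 0 °C
Reagents that add atoms: none
Why: Ketyl–alkyne radical cyclisation: the samarium ketyl of the C15 aldehyde should add 5-exo-dig to the cis-1,3-disposed terminal alkyne and the vinyl radical is reduced and protonated to the C16=C17 methylidene, closing ring D; the carbinol configuration (exo expected, away from the C9 silyl ether) is not critical because steps 15 and 16 reset it.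

Step 15
Reactants: 20 (3R,3aS,4R,7aR)-3-{[(1R,2S,5S,7S)-2-(tert-butyldimethylsilyloxy)-7-hydroxy-6-methylidenebicyclo[3.2.1]oct-3-en-1-yl]methyl}-4,7a-dimethyl-4-(triethylsilyloxy)hexahydroisobenzofuran-1(3H)-one
Product: 21 (3R,3aS,4R,7aR)-3-{[(1S,2S,5S)-2-(tert-butyldimethylsilyloxy)-6-methylidene-7-oxobicyclo[3.2.1]oct-3-en-1-yl]methyl}-4,7a-dimethyl-4-(triethylsilyloxy)hexahydroisobenzofuran-1(3H)-one
Conditions: Dess–Martin periodinane, NaHCO3, CH2Cl2, 0 → 23 °C
Reagents that add atoms: none
Why: Dess–Martin oxidation of the allylic C15 alcohol gives the α-methylene cyclopentanone and so removes the uncontrolled carbinol centre.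

Step 16
Reactants: 21 (3R,3aS,4R,7aR)-3-{[(1S,2S,5S)-2-(tert-butyldimethylsilyloxy)-6-methylidene-7-oxobicyclo[3.2.1]oct-3-en-1-yl]methyl}-4,7a-dimethyl-4-(triethylsilyloxy)hexahydroisobenzofuran-1(3H)-one
Product: 22 (3R,3aS,4R,7aR)-3-{[(1R,2S,5S,7R)-2-(tert-butyldimethylsilyloxy)-7-hydroxy-6-methylidenebicyclo[3.2.1]oct-3-en-1-yl]methyl}-4,7a-dimethyl-4-(triethylsilyloxy)hexahydroisobenzofuran-1(3H)-one
Conditions: NaBH4, CeCl3·7H2O, MeOH, −78 °C
Reagents that add atoms: none
Why: Luche reduction: 1,2-hydride delivery to the enone from the exo face (the side of the one-carbon bridge C14), the endo face being shielded by the three-carbon bridge and the C9 silyl ether, should give the endo (15R) alcohol without touching the lactone.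

Step 17
Reactants: 22 (3R,3aS,4R,7aR)-3-{[(1R,2S,5S,7R)-2-(tert-butyldimethylsilyloxy)-7-hydroxy-6-methylidenebicyclo[3.2.1]oct-3-en-1-yl]methyl}-4,7a-dimethyl-4-(triethylsilyloxy)hexahydroisobenzofuran-1(3H)-one
Product: 23 (1R,2S,5S,7R)-2-(tert-butyldimethylsilyloxy)-1-{[(3R,3aS,4R,7aR)-4,7a-dimethyl-1-oxo-4-(triethylsilyloxy)octahydroisobenzofuran-3-yl]methyl}-6-methylidenebicyclo[3.2.1]oct-3-en-7-yl acetate
Conditions: Ac2O, DMAP, pyridine, 23 °C
Reagents that add atoms: acetic anhydride, CC(=O)OC(C)=O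
Why: DMAP-catalysed acylation of the only free hydroxyl group installs the C15 acetate with retention of configuration.

Step 18
Reactants: 23 (1R,2S,5S,7R)-2-(tert-butyldimethylsilyloxy)-1-{[(3R,3aS,4R,7aR)-4,7a-dimethyl-1-oxo-4-(triethylsilyloxy)octahydroisobenzofuran-3-yl]methyl}-6-methylidenebicyclo[3.2.1]oct-3-en-7-yl acetate
Product: 24 (1S,2S,5S,7R)-2-hydroxy-1-{[(3R,3aS,4R,7aR)-4-hydroxy-4,7a-dimethyl-1-oxooctahydroisobenzofuran-3-yl]methyl}-6-methylidenebicyclo[3.2.1]oct-3-en-7-yl acetate
Conditions: HF·pyridine, THF, 0 → 23 °C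
Reagents that add atoms: none
Why: Fluoride-mediated desilylation under mildly acidic conditions should cleave both silyl ethers while the acetate and lactone survive and acyl migration is suppressed.

Step 19
Reactants: 24 (1S,2S,5S,7R)-2-hydroxy-1-{[(3R,3aS,4R,7aR)-4-hydroxy-4,7a-dimethyl-1-oxooctahydroisobenzofuran-3-yl]methyl}-6-methylidenebicyclo[3.2.1]oct-3-en-7-yl acetate
Product: 25 (1R,5S,7R)-1-{[(3R,3aS,4R,7aR)-4-hydroxy-4,7a-dimethyl-1-oxooctahydroisobenzofuran-3-yl]methyl}-6-methylidene-2-oxobicyclo[3.2.1]oct-3-en-7-yl acetate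
Conditions: Dess–Martin periodinane, NaHCO3, CH2Cl2, 0 °C
Reagents that add atoms: none
Why: Dess–Martin oxidation of the secondary allylic C9 alcohol gives the C9 enone of the target, the tertiary C10 alcohol being inert to the oxidant.

Compound list
1 | 3-oxocyclohex-1-ene-1-carboxylic acid | OC(=O)C1=CC(=O)CCC1 | starting material
2 | tert-butyl 3-oxocyclohex-1-ene-1-carboxylate | CC(C)(C)OC(=O)C1=CC(=O)CCC1 | intermediate
3 | 4-oxobutyl acetate (4-acetoxybutanal) | CC(=O)OCCCC=O | starting material
4 | methylzinc (3R)-3-(tert-butoxycarbonyl)-3-methylcyclohex-1-en-1-olate (zinc enolate, not isolated) | CC(C)(C)OC(=O)[C@]1(C)CCCC(O[Zn]C)=C1 | intermediate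
5 | methylzinc alkoxide of tert-butyl (1R)-2-(4-acetoxy-1-hydroxybutyl)-1-methyl-3-oxocyclohexane-1-carboxylate (zinc aldolate, not isolated, diastereomer mixture) | CC(C)(C)OC(=O)[C@]1(C)CCCC(=O)C1C(O[Zn]C)CCCOC(C)=O | intermediate
6 | tert-butyl (1R)-2-[4-acetoxy-1-(methanesulfonyloxy)butyl]-1-methyl-3-oxocyclohexane-1-carboxylate (diastereomer mixture at the two CH centres) | CC(C)(C)OC(=O)[C@]1(C)CCCC(=O)C1C(OS(C)(=O)=O)CCCOC(C)=O | intermediate
7 | tert-butyl (1R)-2-(4-acetoxybutylidene)-1-methyl-3-oxocyclohexane-1-carboxylate (E/Z mixture) | CC(C)(C)OC(=O)[C@]1(C)CCCC(=O)C1=CCCCOC(C)=O | intermediate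
8 | (1R)-2-(4-acetoxybutylidene)-1-methyl-3-oxocyclohexane-1-carboxylic acid (enone acid, not isolated) | OC(=O)[C@]1(C)CCCC(=O)C1=CCCCOC(C)=O | intermediate
9 | 3-[(3R,3aS,7aR)-7a-methyl-1,4-dioxooctahydroisobenzofuran-3-yl]propyl acetate (cis-fused, side chain on the convex face) | CC(=O)OCCC[C@H]1OC(=O)[C@]2(C)CCCC(=O)[C@H]12 | intermediate
10 | 3-[(3R,3aS,7aR)-7a-methyl-4-methylidene-1-oxooctahydroisobenzofuran-3-yl]propyl acetate | CC(=O)OCCC[C@H]1OC(=O)[C@]2(C)CCCC(=C)[C@H]12 | intermediate
11 | 3-[(3R,3aS,4R,7aR)-4-hydroxy-4,7a-dimethyl-1-oxooctahydroisobenzofuran-3-yl]propyl acetate | CC(=O)OCCC[C@H]1OC(=O)[C@]2(C)CCC[C@@](C)(O)[C@H]12 | intermediate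
12 | 3-[(3R,3aS,4R,7aR)-4,7a-dimethyl-1-oxo-4-(triethylsilyloxy)octahydroisobenzofuran-3-yl]propyl acetate | CC(=O)OCCC[C@H]1OC(=O)[C@]2(C)CCC[C@@](C)(O[Si](CC)(CC)CC)[C@H]12 | intermediate
13 | (3R,3aS,4R,7aR)-3-(3-hydroxypropyl)-4,7a-dimethyl-4-(triethylsilyloxy)hexahydroisobenzofuran-1(3H)-one | OCCC[C@H]1OC(=O)[C@]2(C)CCC[C@@](C)(O[Si](CC)(CC)CC)[C@H]12 | intermediate
14 | 3-[(3R,3aS,4R,7aR)-4,7a-dimethyl-1-oxo-4-(triethylsilyloxy)octahydroisobenzofuran-3-yl]propanal | O=CCC[C@H]1OC(=O)[C@]2(C)CCC[C@@](C)(O[Si](CC)(CC)CC)[C@H]12 | intermediate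
15 | 2-{[(3R,3aS,4R,7aR)-4,7a-dimethyl-1-oxo-4-(triethylsilyloxy)octahydroisobenzofuran-3-yl]methyl}prop-2-enal | O=CC(=C)C[C@H]1OC(=O)[C@]2(C)CCC[C@@](C)(O[Si](CC)(CC)CC)[C@H]12 | intermediate
16 | glutaconaldehyde potassium salt (potassium (1E,3E)-5-oxopenta-1,3-dien-1-olate) | O=C/C=C/C=C/[O-].[K+] | starting material
17 | (2E,4E)-5-(tert-butyldimethylsilyloxy)penta-2,4-dienal | O=C/C=C/C=C/O[Si](C)(C)C(C)(C)C | intermediate
18 | tert-butyl[(1E,3E)-hexa-1,3-dien-5-yn-1-yloxy]dimethylsilane | C#C/C=C/C=C/O[Si](C)(C)C(C)(C)C | intermediate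
19 | (1S,2S,5S)-2-(tert-butyldimethylsilyloxy)-5-ethynyl-1-{[(3R,3aS,4R,7aR)-4,7a-dimethyl-1-oxo-4-(triethylsilyloxy)octahydroisobenzofuran-3-yl]methyl}cyclohex-3-ene-1-carbaldehyde (CHO, OSi and ethynyl all cis) | C#C[C@@H]1C=C[C@H](O[Si](C)(C)C(C)(C)C)[C@@](C[C@H]2OC(=O)[C@]3(C)CCC[C@@](C)(O[Si](CC)(CC)CC)[C@H]23)(C1)C=O | intermediate
20 | (3R,3aS,4R,7aR)-3-{[(1R,2S,5S,7S)-2-(tert-butyldimethylsilyloxy)-7-hydroxy-6-methylidenebicyclo[3.2.1]oct-3-en-1-yl]methyl}-4,7a-dimethyl-4-(triethylsilyloxy)hexahydroisobenzofuran-1(3H)-one (exo C15 alcohol expected; either epimer is carried on) | C=C1[C@@H]2C=C[C@H](O[Si](C)(C)C(C)(C)C)[C@@](C[C@H]3OC(=O)[C@]4(C)CCC[C@@](C)(O[Si](CC)(CC)CC)[C@H]34)(C2)[C@H]1O | intermediate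
21 | (3R,3aS,4R,7aR)-3-{[(1S,2S,5S)-2-(tert-butyldimethylsilyloxy)-6-methylidene-7-oxobicyclo[3.2.1]oct-3-en-1-yl]methyl}-4,7a-dimethyl-4-(triethylsilyloxy)hexahydroisobenzofuran-1(3H)-one | C=C1[C@@H]2C=C[C@H](O[Si](C)(C)C(C)(C)C)[C@@](C[C@H]3OC(=O)[C@]4(C)CCC[C@@](C)(O[Si](CC)(CC)CC)[C@H]34)(C2)C1=O | intermediate
22 | (3R,3aS,4R,7aR)-3-{[(1R,2S,5S,7R)-2-(tert-butyldimethylsilyloxy)-7-hydroxy-6-methylidenebicyclo[3.2.1]oct-3-en-1-yl]methyl}-4,7a-dimethyl-4-(triethylsilyloxy)hexahydroisobenzofuran-1(3H)-one (endo C15 alcohol) | C=C1[C@@H]2C=C[C@H](O[Si](C)(C)C(C)(C)C)[C@@](C[C@H]3OC(=O)[C@]4(C)CCC[C@@](C)(O[Si](CC)(CC)CC)[C@H]34)(C2)[C@@H]1O | intermediate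
23 | (1R,2S,5S,7R)-2-(tert-butyldimethylsilyloxy)-1-{[(3R,3aS,4R,7aR)-4,7a-dimethyl-1-oxo-4-(triethylsilyloxy)octahydroisobenzofuran-3-yl]methyl}-6-methylidenebicyclo[3.2.1]oct-3-en-7-yl acetate | C=C1[C@@H]2C=C[C@H](O[Si](C)(C)C(C)(C)C)[C@@](C[C@H]3OC(=O)[C@]4(C)CCC[C@@](C)(O[Si](CC)(CC)CC)[C@H]34)(C2)[C@@H]1OC(C)=O | intermediate
24 | (1S,2S,5S,7R)-2-hydroxy-1-{[(3R,3aS,4R,7aR)-4-hydroxy-4,7a-dimethyl-1-oxooctahydroisobenzofuran-3-yl]methyl}-6-methylidenebicyclo[3.2.1]oct-3-en-7-yl acetate | C=C1[C@@H]2C=C[C@H](O)[C@@](C[C@H]3OC(=O)[C@]4(C)CCC[C@@](C)(O)[C@H]34)(C2)[C@@H]1OC(C)=O | intermediate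
25 | (1R,5S,7R)-1-{[(3R,3aS,4R,7aR)-4-hydroxy-4,7a-dimethyl-1-oxooctahydroisobenzofuran-3-yl]methyl}-6-methylidene-2-oxobicyclo[3.2.1]oct-3-en-7-yl acetate (CNP0172716.1) | C=C1[C@@H]2C=CC(=O)[C@@](C[C@H]3OC(=O)[C@]4(C)CCC[C@@](C)(O)[C@H]34)(C2)[C@@H]1OC(C)=O | target

Total step count: 19. Longest linear sequence: 17 steps (steps 1–10 and 13–19; steps 11–12 make the diene).

Steps most likely to fail

Step 13 (Diels–Alder reaction). The boron catalyst may be sequestered by the lactone carbonyl and the silyl ether oxygens, or may discriminate poorly between the two faces of an enal that already carries remote stereocentres, so that both endo adducts form. Should only the sense of induction be wrong, the mirror-image catalyst is the first remedy. The fallback gives up reagent control and sets out from 15 (with 18): the cycloaddition is promoted by an achiral aluminium Lewis acid (Me2AlCl, CH2Cl2, −78 °C), which keeps the regio- and endo-control that the reactants themselves provide. Because the lactone stereocentres are already in place, the two endo adducts are diastereomers; chromatography separates 19 from the ring-C antipodal adduct F1, which is discarded, and the route resumes at 19.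

Step 6 (hydration at C10). Capture of the planar tertiary C10 radical by O2 may be poorly face-selective, giving both carbinol epimers. The fallback sets out from 10 and replaces the radical step by a concerted, sterically governed oxygen transfer: dimethyldioxirane in acetone at 0 °C should epoxidise the methylidene group from the convex face to give the spiro-epoxide F2. LiI with AcOH in THF opens it at the primary carbon to the iodohydrin F3, and Bu3SnH with AIBN in toluene at 80 °C removes the iodine, returning to the route at 11.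

Step 2 (conjugate addition–aldol). The zinc enolate, flanked by the new quaternary centre, may add too slowly to the aldehyde, or the aldolate may revert by retro-aldol cleavage before it is sulfonylated. The fallback sets out from 2: after the same copper-catalysed conjugate addition the enolate is quenched with Me3SiOTf to give the silyl enol ether F4, which is isolated. A Mukaiyama aldol addition to 3 (BF3·OEt2, CH2Cl2, −78 °C) then gives the β-hydroxy ketone F5, and MsCl with Et3N converts it into 6, where the route resumes.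

Further compounds
F1 | step 13 | (1R,2R,5R)-2-(tert-butyldimethylsilyloxy)-5-ethynyl-1-{[(3R,3aS,4R,7aR)-4,7a-dimethyl-1-oxo-4-(triethylsilyloxy)octahydroisobenzofuran-3-yl]methyl}cyclohex-3-ene-1-carbaldehyde | C#C[C@H]1C=C[C@@H](O[Si](C)(C)C(C)(C)C)[C@](C[C@H]2OC(=O)[C@]3(C)CCC[C@@](C)(O[Si](CC)(CC)CC)[C@H]23)(C1)C=O
F2 | step 6 | 3-[(3R,3aS,4R,7aR)-7a-methyl-1-oxohexahydrospiro[isobenzofuran-4,2'-oxiran]-3-yl]propyl acetate (epoxide oxygen on the convex face) | CC(=O)OCCC[C@H]1OC(=O)[C@]2(C)CCC[C@@]3(OC3)[C@H]12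
F3 | step 6 | 3-[(3R,3aS,4R,7aR)-4-hydroxy-4-(iodomethyl)-7a-methyl-1-oxooctahydroisobenzofuran-3-yl]propyl acetate | CC(=O)OCCC[C@H]1OC(=O)[C@]2(C)CCC[C@@](CI)(O)[C@H]12
F4 | step 2 | tert-butyl (1R)-1-methyl-3-(trimethylsilyloxy)cyclohex-2-ene-1-carboxylate | CC(C)(C)OC(=O)[C@]1(C)CCCC(O[Si](C)(C)C)=C1
F5 | step 2 | tert-butyl (1R)-2-(4-acetoxy-1-hydroxybutyl)-1-methyl-3-oxocyclohexane-1-carboxylate (diastereomer mixture) | CC(C)(C)OC(=O)[C@]1(C)CCCC(=O)C1C(O)CCCOC(C)=O
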